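**The false exit.** A molecule of open intermediate cannot be counted as gone the moment it meets free catalyst, since the catalyst intermediate so formed can fall apart and hand it back. I wanted the time it really takes to leave.

| flask | substrate | reagent | free catalyst | time | remark |
|---|---|---|---|---|---|
| Tuesday's | 0.030 M (in portions, 3) | 1.80 equiv | 0.63 mol% | 8.0 h | the portions of substrate follow each other after 2.0 h, the first at the start |
| Saturday's | 0.050 M (in portions, 3) | 1.80 equiv | 0.63 mol% | 8.0 h | the portions of substrate follow each other after 2.0 h, the first at the start |
| Thursday's | 0.080 M (in portions, 3) | 1.80 equiv | 0.63 mol% | 8.0 h | the portions of substrate follow each other after 2.0 h, the first at the start |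

- [open intermediate] at the end for Tuesday's, Saturday's, Thursday's, in this order
- how that number moves from the first to the last of them (rises all the way / falls all the way / hardly changes / falls, then rises / rises, then falls)

    substrate + free catalyst → free catalyst + open intermediate (k1 = 3800 M⁻¹ h⁻¹)
    free catalyst + open intermediate ⇌ catalyst intermediate (K2 = 19 M⁻¹, k2 = 690 M⁻¹ h⁻¹)
    reagent + catalyst intermediate → free catalyst + target (k3 = 1000 M⁻¹ h⁻¹)
    target ⇌ isomer of the product (K4 = 0.48, k4 = 0.015 h⁻¹)

**Drain half-life.** On Tuesday's charge, forward capture has a half-life of 5.3 h. The catalyst intermediate then reverts at 36.3 h⁻¹ or meets reagent at 54.0 h⁻¹, so a fraction 0.598 of captures goes on to target. Dividing the capture half-life by this fraction gave 8.89 h, the drain half-life, a pseudo-first-order time reckoned with reagent as charged and the catalyst wholly free, which is why I used it for a floor. Catalyst and reagent both scale with the charge, so Saturday's came to 4.48 h and Thursday's to 2.50 h, which is shorter.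

**The bracket.** From above, open intermediate cannot exceed the charge: 0.030 M, 0.050 M, 0.080 M. I could go no lower by hand, as that needs the free catalyst and reagent along the way. From below, I took each portion as turned into open intermediate the moment it was added, and drained at that half-life from then on. Exposing Thursday's whole charge for 8.0 h gave a floor of 0.00871 M. Exposing the portions for 8.0 h, 6.00 h and 4.00 h gave floors of 0.0189 M on Tuesday's, 0.0204 M on Saturday's and 0.0167 M on Thursday's. These floors rise and then fall, while the ceilings rise throughout, so the bracket left the shape open.

**The outcome.** The forecast, holding that “its capture by the tiny amount of catalyst is much slower than its formation”, gave 0.0214 M, 0.027 M and 0.0253 M, rises, then falls, and these stood inside the bracket. The simulation gave 0.0213 M, 0.0268 M and 0.0256 M, rises, then falls, above my floor in each flask.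

**What ran when.** In Tuesday's flask the turning of substrate had half of its turnover behind it by 3.22 h and the step to target by 5.23 h, and with a drain half-life of 8.89 h, longer than the 8.0 h run, open intermediate stood at 71.1% of the charge at the end. In Thursday's flask, with a drain half-life of 2.50 h, shorter than the run, open intermediate stood at 37.0% of the whole charge at 4.00 h, just before the last addition, and at 32.0% at 8.00 h, when target had reached 64.6%.

The constants used here belong to no real substance; the rest is arithmetic.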